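**Retrosynthetic overview**
1. Target 21 ← β,γ-epoxy aldehyde (E1cB epoxide opening gives the γ-hydroxy enal) ← epoxidation of a C6=C7 alkene anti to the angular methyl.
2. Side chain: C12–C13 bond by hydroboration / B-alkyl Suzuki–Miyaura coupling of a C9 vinyl group with a (Z)-β-iodo enoate, which fixes the enoate geometry.
3. Rings A and B are formed together in step 5: a catalytic asymmetric inverse-demand intramolecular [4+2] of an acyclic tetraenal (bonds C5–C10 and C8–C9) sets C5, C9 and C10.
4. The tetraenal comes from 5-chloropent-1-yne (carboalumination/Negishi coupling), isobutyronitrile (quaternary C4) and methoxybutenyne (dienal).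

Atom labels C1–C17 follow labdane numbering: C5/C10 ring fusion, C4 gem-dimethyl, C6 carbinol, C7=C8, C17 formyl carbon, C9 side-chain carbon, C11–C16 side chain.

The facial sense of the chiral catalyst in step 5 is not assigned in advance; its enantiomer is chosen by trial.

**Route**

Step 1
Reactants: 1 5-chloropent-1-yne; 2 bromoethene (vinyl bromide)
Product: 4 (3E)-7-chloro-4-methylhepta-1,3-diene, via alkenylalane 3 (not isolated)
Conditions: Me3Al (2 equiv), Cp2ZrCl2 (20 mol%), CH2Cl2, 0 °C → rt; then 2 (1 M in THF), Pd(PPh3)4 (3 mol%), ZnCl2 (20 mol%), THF, rt; aqueous work-up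
Reagents that add atoms: trimethylaluminium C[Al](C)C
Why: Zirconium-catalysed Negishi carboalumination adds Me and Al syn across the terminal alkyne (Me to the internal carbon), and the alkenylalane couples with vinyl bromide with retention (Negishi coupling), fixing the (E)-trisubstituted alkene that later makes the C10 methyl and the C9 substituent cis.

Step 2
Reactants: 4 (3E)-7-chloro-4-methylhepta-1,3-diene; 5 2-methylpropanenitrile (isobutyronitrile)
Product: 6 (6E)-2,2,6-trimethylnona-6,8-dienenitrile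
Conditions: LiN(i-Pr)2, THF, −78 °C; then 4, NaI (10 mol%), DMPU, −78 °C → rt
Reagents that add atoms: none
Why: SN2 alkylation of the α-cyano carbanion (nitrile anion alkylation with in situ Finkelstein activation) builds the quaternary gem-dimethyl carbon C4; no stereocentre is formed.

Step 3
Reactants: 6 (6E)-2,2,6-trimethylnona-6,8-dienenitrile
Product: 7 (6E)-2,2,6-trimethylnona-6,8-dienal
Conditions: i-Bu2AlH (1.2 equiv), CH2Cl2, −78 °C; then 1 M aq. HCl, 0 °C
Reagents that add atoms: water O
Why: Partial nitrile reduction: the hydride adds once to give an N-aluminio imine that is hydrolysed to the aldehyde, and the diene is inert to the reagent.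

Step 4
Reactants: 7 (6E)-2,2,6-trimethylnona-6,8-dienal; 8 (Z)-1-methoxybut-1-en-3-yne
Product: 11 (2E,4E,10E)-6,6,10-trimethyltrideca-2,4,10,12-tetraenal, via propargylic alkoxide 9 (not isolated), via dienol ether alcohol 10 (not isolated)
Conditions: 8, n-BuLi, THF, −78 °C; then 7, −78 → 0 °C; LiAlH4, 0 °C → rt; then 1 M aq. HCl, THF, 0 °C → rt
Reagents that add atoms: water O
Why: Acetylide 1,2-addition, alkoxide-directed trans-hydroalumination of the propargylic alkoxide, then acid-promoted loss of the hydroxyl with enol ether hydrolysis (four-carbon homologation with a methoxybutenyne linchpin) gives the thermodynamic (2E,4E)-dienal.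

Step 5
Reactants: 11 (2E,4E,10E)-6,6,10-trimethyltrideca-2,4,10,12-tetraenal
Product: 13 (1R,2R,4aR,8aS)-2-(dimethoxymethyl)-1-ethenyl-5,5,8a-trimethyl-1,2,4a,5,6,7,8,8a-octahydronaphthalene, via cycloadduct aldehyde 12 (not isolated)
Conditions: B-(o-tolyl) oxazaborolidine from α,α-diphenylprolinol (20 mol%, using the enantiomer that gives 12), Tf2NH (18 mol%), CH2Cl2 (0.01 M), −78 → −40 °C; then HC(OMe)3, MeOH, −40 → 0 °C; Et3N quench
Reagents that add atoms: trimethyl orthoformate COC(OC)OC
Why: Proposed new method: the boron-bound (2E,4E)-dienal is an electron-poor 4π unit whose electrophilic C5 is attacked by the doubly alkylated terminus C10 of the 1,3-diene (ring A, the only ring size within reach), and the resulting allyl cation/boron dienolate pair closes C8–C9 (ring B), i.e. an asynchronous inverse-electron-demand intramolecular Diels–Alder reaction; the 1,3-diene cannot serve as the 4π partner because its (Z)-methyl blocks the s-cis form; the endo transition state (C11=C12 vinyl and C10 methyl under the dienal, tether exo, ring A chair) gives the trans ring fusion, the (E)-alkene makes C10-Me and the C9 vinyl cis, the catalyst shields one face of the dienal so C5, C9 and C10 are set in one absolute sense, and the aldehyde is trapped in the same flask as its dimethyl acetal before it can conjugate; closest known reaction types are Lewis acid-catalysed intramolecular Diels–Alder reactions of 1,3,9-decatrienes, chiral oxazaborolidinium-catalysed Diels–Alder reactions of enals, and polar (ionic) [4+2] cycloadditions with dienes as 2π partners.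

Step 6
Reactants: 14 methyl 4-hydroxybut-2-ynoate
Product: 15 methyl (2Z)-4-hydroxy-3-iodobut-2-enoate
Conditions: LiI (1.5 equiv), AcOH (1.5 equiv), MeCN, 70 °C
Reagents that add atoms: lithium iodide [Li+].[I-]
Why: Conjugate hydroiodination of the ynoate: iodide adds to C3 and the allenolate is protonated anti, so I is cis to CO2Me and CH2OH is trans to it (no lactonisation possible).

Step 7
Reactants: 13 (1R,2R,4aR,8aS)-2-(dimethoxymethyl)-1-ethenyl-5,5,8a-trimethyl-1,2,4a,5,6,7,8,8a-octahydronaphthalene; 15 methyl (2Z)-4-hydroxy-3-iodobut-2-enoate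
Product: 17 methyl (2E)-5-[(1R,2R,4aR,8aS)-2-(dimethoxymethyl)-5,5,8a-trimethyl-1,2,4a,5,6,7,8,8a-octahydronaphthalen-1-yl]-3-(hydroxymethyl)pent-2-enoate, via alkylborane 16 (not isolated)
Conditions: 9-BBN dimer, THF, 0 → 40 °C; then 15, PdCl2(dppf) (5 mol%), AsPh3 (10 mol%), Cs2CO3, DMF/THF/H2O, rt
Reagents that add atoms: none
Why: 9-BBN hydroborates only the monosubstituted vinyl group (anti-Markovnikov; the hindered ring alkene and the acetal are untouched), and the B-alkyl Suzuki–Miyaura coupling proceeds with retention at the vinyl iodide, so the new chain is cis to CO2Me as in the target.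

Step 8
Reactants: 17 methyl (2E)-5-[(1R,2R,4aR,8aS)-2-(dimethoxymethyl)-5,5,8a-trimethyl-1,2,4a,5,6,7,8,8a-octahydronaphthalen-1-yl]-3-(hydroxymethyl)pent-2-enoate
Product: 18 methyl (2E)-5-[(1R,2R,4aR,8aS)-2-(dimethoxymethyl)-5,5,8a-trimethyl-1,2,4a,5,6,7,8,8a-octahydronaphthalen-1-yl]-3-[(formyloxy)methyl]pent-2-enoate
Conditions: HCO2H, DCC, CH2Cl2, 0 °C (premixed); then 17, DMAP (10 mol%), 0 °C
Reagents that add atoms: formic acid OC=O
Why: Steglich-type esterification of the only free hydroxyl with formic anhydride made in the flask; premixing keeps free acid away from the acetal.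

Step 9
Reactants: 18 methyl (2E)-5-[(1R,2R,4aR,8aS)-2-(dimethoxymethyl)-5,5,8a-trimethyl-1,2,4a,5,6,7,8,8a-octahydronaphthalen-1-yl]-3-[(formyloxy)methyl]pent-2-enoate
Product: 19 methyl (2E)-5-[(1R,2S,3R,4S,4aR,8aS)-2-(dimethoxymethyl)-3,4-epoxy-5,5,8a-trimethyldecahydronaphthalen-1-yl]-3-[(formyloxy)methyl]pent-2-enoate
Conditions: mCPBA, NaHCO3, CH2Cl2, 0 °C → rt
Reagents that add atoms: mCPBA OOC(=O)c1cccc(Cl)c1
Why: Prilezhaev epoxidation of the only electron-rich alkene (the enoate does not react); the face syn to the axial C10 methyl, the axial C4 methyl and the pseudo-axial acetal is blocked, so oxygen is delivered anti to the angular methyl, which sets the C6–O configuration.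

Step 10
Reactants: 19 methyl (2E)-5-[(1R,2S,3R,4S,4aR,8aS)-2-(dimethoxymethyl)-3,4-epoxy-5,5,8a-trimethyldecahydronaphthalen-1-yl]-3-[(formyloxy)methyl]pent-2-enoate
Product: 21 methyl (2E)-3-[(formyloxy)methyl]-5-[(1S,4R,4aR,8aS)-2-formyl-4-hydroxy-5,5,8a-trimethyl-1,4,4a,5,6,7,8,8a-octahydronaphthalen-1-yl]pent-2-enoate, via epoxy aldehyde 20 (not isolated)
Conditions: SiO2, 10% aq. oxalic acid, CH2Cl2, rt; then Et3N, CH2Cl2, 0 °C
Reagents that add atoms: water O
Why: Mild acetal hydrolysis unmasks the β,γ-epoxy aldehyde, which enolises towards C8 and opens the epoxide by E1cB β-elimination to the γ-hydroxy enal; the C6–O bond is not broken (configuration retained) and the C8 stereocentre is erased.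

**Compound list**
1 | 5-chloropent-1-yne | C#CCCCCl | starting material
2 | bromoethene (vinyl bromide) | C=CBr | starting material
3 | (E)-(5-chloro-2-methylpent-1-en-1-yl)dimethylalumane (not isolated) | C[Al](C)/C=C(\C)CCCCl | intermediate
4 | (3E)-7-chloro-4-methylhepta-1,3-diene | C=C/C=C(\C)CCCCl | intermediate
5 | 2-methylpropanenitrile (isobutyronitrile) | CC(C)C#N | starting material
6 | (6E)-2,2,6-trimethylnona-6,8-dienenitrile | N#CC(C)(C)CCC/C(C)=C/C=C | intermediate
7 | (6E)-2,2,6-trimethylnona-6,8-dienal | O=CC(C)(C)CCC/C(C)=C/C=C | intermediate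
8 | (Z)-1-methoxybut-1-en-3-yne | CO/C=C\C#C | starting material
9 | (1Z,10E)-1-methoxy-6,6,10-trimethyltrideca-1,10,12-trien-3-yn-5-ol, racemic carbinol, present as its lithium alkoxide (not isolated) | CO/C=C\C#CC(O)C(C)(C)CCC/C(C)=C/C=C | intermediate
10 | (1Z,3E,10E)-1-methoxy-6,6,10-trimethyltrideca-1,3,10,12-tetraen-5-ol, racemic carbinol (not isolated) | CO/C=C\C=C\C(O)C(C)(C)CCC/C(C)=C/C=C | intermediate
11 | (2E,4E,10E)-6,6,10-trimethyltrideca-2,4,10,12-tetraenal | O=C/C=C/C=C/C(C)(C)CCC/C(C)=C/C=C | intermediate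
12 | (1R,2R,4aR,8aS)-1-ethenyl-5,5,8a-trimethyl-1,2,4a,5,6,7,8,8a-octahydronaphthalene-2-carbaldehyde; trans-fused, CHO, vinyl and angular methyl all cis (not isolated) | C=C[C@@H]1[C@H](C=O)C=C[C@@H]2C(C)(C)CCC[C@@]12C | intermediate
13 | (1R,2R,4aR,8aS)-2-(dimethoxymethyl)-1-ethenyl-5,5,8a-trimethyl-1,2,4a,5,6,7,8,8a-octahydronaphthalene | C=C[C@@H]1[C@H](C(OC)OC)C=C[C@@H]2C(C)(C)CCC[C@@]12C | intermediate
14 | methyl 4-hydroxybut-2-ynoate | COC(=O)C#CCO | starting material
15 | methyl (2Z)-4-hydroxy-3-iodobut-2-enoate | COC(=O)/C=C(\I)CO | intermediate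
16 | 9-{2-[(1R,2R,4aR,8aS)-2-(dimethoxymethyl)-5,5,8a-trimethyl-1,2,4a,5,6,7,8,8a-octahydronaphthalen-1-yl]ethyl}-9-borabicyclo[3.3.1]nonane (not isolated) | C(C[C@@H]3[C@H](C(OC)OC)C=C[C@@H]4C(C)(C)CCC[C@@]34C)B1C2CCCC1CCC2 | intermediate
17 | methyl (2E)-5-[(1R,2R,4aR,8aS)-2-(dimethoxymethyl)-5,5,8a-trimethyl-1,2,4a,5,6,7,8,8a-octahydronaphthalen-1-yl]-3-(hydroxymethyl)pent-2-enoate | COC(=O)/C=C(\CC[C@@H]1[C@H](C(OC)OC)C=C[C@@H]2C(C)(C)CCC[C@@]12C)CO | intermediate
18 | methyl (2E)-5-[(1R,2R,4aR,8aS)-2-(dimethoxymethyl)-5,5,8a-trimethyl-1,2,4a,5,6,7,8,8a-octahydronaphthalen-1-yl]-3-[(formyloxy)methyl]pent-2-enoate | COC(=O)/C=C(\CC[C@@H]1[C@H](C(OC)OC)C=C[C@@H]2C(C)(C)CCC[C@@]12C)COC=O | intermediate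
19 | methyl (2E)-5-[(1R,2S,3R,4S,4aR,8aS)-2-(dimethoxymethyl)-3,4-epoxy-5,5,8a-trimethyldecahydronaphthalen-1-yl]-3-[(formyloxy)methyl]pent-2-enoate; oxirane on the face opposite the angular methyl | COC(=O)/C=C(\CC[C@@H]1[C@H](C(OC)OC)[C@H]3O[C@H]3[C@@H]2C(C)(C)CCC[C@@]12C)COC=O | intermediate
20 | methyl (2E)-5-[(1R,2S,3R,4S,4aR,8aS)-3,4-epoxy-2-formyl-5,5,8a-trimethyldecahydronaphthalen-1-yl]-3-[(formyloxy)methyl]pent-2-enoate (not isolated) | COC(=O)/C=C(\CC[C@@H]1[C@H](C=O)[C@H]3O[C@H]3[C@@H]2C(C)(C)CCC[C@@]12C)COC=O | intermediate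
21 | methyl (2E)-3-[(formyloxy)methyl]-5-[(1S,4R,4aR,8aS)-2-formyl-4-hydroxy-5,5,8a-trimethyl-1,4,4a,5,6,7,8,8a-octahydronaphthalen-1-yl]pent-2-enoate (CNP0134813.1) | COC(=O)/C=C(\CC[C@@H]1C(C=O)=C[C@@H](O)[C@@H]2C(C)(C)CCC[C@@]12C)COC=O | target

**Totals**
Total steps: 10. Longest linear sequence: 9 (steps 1–5 and 7–10; step 6 makes the side-chain partner).

**Steps most likely to fail, with fallbacks**

Step 5 (the ring-forming step) is the main risk. The boron-bound dienal may be too weak an electrophile, the exo mode would give the cis-fused decalin, and the level of enantiocontrol is unproven. The fallback sets out from 11 and comes back at 13. Compound 11 is condensed with anti-pentane-2,4-diol of the appropriate handedness (PPTS, MgSO4, CH2Cl2) to the chiral dienyl acetal trans-4,6-dimethyl-2-[(1E,3E,9E)-5,5,9-trimethyldodeca-1,3,9,11-tetraen-1-yl]-1,3-dioxane F1. TMSOTf (CH2Cl2, −78 °C) opens the acetal to a dienyl oxocarbenium ion, far more electrophilic than the boron-bound aldehyde, which undergoes the same ring A/ring B closure; the tethered silyl ether then recloses to the bicyclic acetal 2-[(1R,2R,4aR,8aS)-1-ethenyl-5,5,8a-trimethyl-1,2,4a,5,6,7,8,8a-octahydronaphthalen-2-yl]-trans-4,6-dimethyl-1,3-dioxane F2. The diastereomers are separated by chromatography, so enantiopurity no longer rests on catalyst control (the diol enantiomer is chosen so that the major diastereomer carries the needed core). Acid methanolysis (HC(OMe)3, MeOH, CSA) then gives 13.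

Step 7 is at risk because the vinyl group sits next to a quaternary carbon and an axial acetal, so hydroboration or transmetalation may be slow, and the (Z)-iodo enoate can isomerise under base. The fallback sets out from 13 and comes back at 17. Hydroboration of 13 with 9-BBN followed by I2/NaOMe gives the primary iodide (1R,2R,4aR,8aS)-2-(dimethoxymethyl)-1-(2-iodoethyl)-5,5,8a-trimethyl-1,2,4a,5,6,7,8,8a-octahydronaphthalene F3. This is joined to 15 by a base-free nickel-catalysed reductive cross-electrophile coupling (NiI2, 4,4'-di-tert-butyl-2,2'-bipyridine, Mn powder, DMA, rt), which keeps the vinyl iodide geometry and gives 17.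

Step 10 is at risk because acid may open the epoxide (by water or by the neighbouring acetal oxygen) or cleave the formate before the aldehyde is free. The fallback sets out from 18 and comes back at 21, and installs the C6 oxygen by a different reaction. Compound 18 is hydrolysed with deliberate conjugation (TsOH, acetone/H2O; then DBU) to the conjugated enal methyl (2E)-5-[2-formyl-5,5,8a-trimethyl-1,4,4a,5,6,7,8,8a-octahydronaphthalen-1-yl]-3-[(formyloxy)methyl]pent-2-enoate F4 (ring configuration as in 21). TBSOTf/Et3N (CH2Cl2, −78 °C) converts it into the silyl dienol ether methyl (2E)-5-[2-{[(tert-butyldimethylsilyl)oxy]methylidene}-5,5,8a-trimethyl-1,2,4a,5,6,7,8,8a-octahydronaphthalen-1-yl]-3-[(formyloxy)methyl]pent-2-enoate F5. DMDO (acetone, −78 °C) oxidises the ring alkene of the dienol ether from the face opposite the angular methyl (vinylogous Rubottom oxidation), and mild desilylation on work-up gives 21.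

**Further compounds**
F1 | step 5 | trans-4,6-dimethyl-2-[(1E,3E,9E)-5,5,9-trimethyldodeca-1,3,9,11-tetraen-1-yl]-1,3-dioxane, single enantiomer, hand of the diol unit not drawn here or in F2 | CC1CC(C)OC(/C=C/C=C/C(C)(C)CCC/C(C)=C/C=C)O1
F2 | step 5 | 2-[(1R,2R,4aR,8aS)-1-ethenyl-5,5,8a-trimethyl-1,2,4a,5,6,7,8,8a-octahydronaphthalen-2-yl]-trans-4,6-dimethyl-1,3-dioxane | C=C[C@@H]1[C@H](C3OC(C)CC(C)O3)C=C[C@@H]2C(C)(C)CCC[C@@]12C
F3 | step 7 | (1R,2R,4aR,8aS)-2-(dimethoxymethyl)-1-(2-iodoethyl)-5,5,8a-trimethyl-1,2,4a,5,6,7,8,8a-octahydronaphthalene | ICC[C@@H]1[C@H](C(OC)OC)C=C[C@@H]2C(C)(C)CCC[C@@]12C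
F4 | step 10 | methyl (2E)-5-[2-formyl-5,5,8a-trimethyl-1,4,4a,5,6,7,8,8a-octahydronaphthalen-1-yl]-3-[(formyloxy)methyl]pent-2-enoate, ring configuration as in 21 | COC(=O)/C=C(\CC[C@@H]1C(C=O)=CC[C@@H]2C(C)(C)CCC[C@@]12C)COC=O
F5 | step 10 | methyl (2E)-5-[2-{[(tert-butyldimethylsilyl)oxy]methylidene}-5,5,8a-trimethyl-1,2,4a,5,6,7,8,8a-octahydronaphthalen-1-yl]-3-[(formyloxy)methyl]pent-2-enoate, ring configuration as in 21, enol ether geometry not defined | COC(=O)/C=C(\CC[C@@H]1C(=CO[Si](C)(C)C(C)(C)C)C=C[C@@H]2C(C)(C)CCC[C@@]12C)COC=O
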